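The final disconnection is global debenzylation of the nonabenzyl ether of the target. In that ether, the dihydrofuran ring fused to the styryl-bearing resorcinol ring (ring E: O1–C2–C3–C3a–C7a) is cut between C2 and C3 and one nitrogen atom is placed in the gap. This gives a six-membered 3,4-dihydro-2H-1,3-benzoxazine; loss of that nitrogen as N2 contracts six atoms to five and forms C2–C3 with both stereocentres.
Enabling feature: C2 lies between O1 and a 2,4-dioxygenated aryl ring. C3 is doubly benzylic and is clamped between the two ortho oxygens of the resorcinol ring (O1 on C7a, OH on C4). Both carbons give stabilised radicals without β-hydrogen, and O1–C2–N is an N,O-acetal, so the oxazine is simply the condensation product of an aldehyde (C2) and a Betti-type aminoresorcinol (C3).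
Aminoresorcinol fragment: the C3–aryl bond comes from adding a protected oxyresveratrol, lithiated between its two OMOM groups, to the tert-butanesulfinyl imine of 3,5-bis(benzyloxy)benzaldehyde. The stilbene comes from a Horner–Wadsworth–Emmons olefination.
Aldehyde fragment: the other dihydrobenzofuran is made by enantioselective intramolecular C–H insertion of a diaryl (donor/donor) rhodium carbene, acid epimerisation at its C2 to trans, then Br → CHO.
Ring order: first dihydrofuran ring (step 7), oxazine ring (step 16), contraction of the oxazine to the second dihydrofuran ring (step 17).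
Key step: step 17

Assumption: the absolute sense of induction in step 7 (catalyst antipode) and step 14 (open transition state of the aryllithium in THF) is assigned by analogy with the closest known cases; if a first run shows the opposite sense, the mirror-image catalyst or auxiliary is used and nothing else changes.

Step 1
Reactants: 1 2,4-bis(benzyloxy)benzaldehyde
Product: 2 [2,4-bis(benzyloxy)phenyl]methanol
Conditions: NaBH4, MeOH/THF, 0 °C; H2O
Reagents that add atoms: none
Why: Borohydride reduction of an aryl aldehyde, to which benzyl ethers are inert.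

Step 2
Reactants: 3 5-bromo-2,4-dihydroxybenzaldehyde
Product: 4 4-(benzyloxy)-5-bromo-2-hydroxybenzaldehyde
Conditions: BnBr (1.05 equiv), NaHCO3, MeCN, 80 °C
Reagents that add atoms: benzyl bromide BrCc1ccccc1
Why: Williamson etherification that is regioselective because the 2-OH is hydrogen-bonded to the formyl group, so only the more acidic 4-OH is deprotonated by the weak base.

Step 3
Reactants: 4 4-(benzyloxy)-5-bromo-2-hydroxybenzaldehyde; 2 [2,4-bis(benzyloxy)phenyl]methanol
Product: 5 4-(benzyloxy)-2-{[2,4-bis(benzyloxy)phenyl]methoxy}-5-bromobenzaldehyde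
Conditions: PPh3, DIAD, THF, 0 °C to rt
Reagents that add atoms: none
Why: Mitsunobu etherification joins the remaining phenol to the primary benzylic alcohol under neutral conditions, so no unstable 2,4-dialkoxybenzyl halide has to be handled.

Step 4
Reactants: 5 4-(benzyloxy)-2-{[2,4-bis(benzyloxy)phenyl]methoxy}-5-bromobenzaldehyde; 6 1,3-bis(benzyloxy)-5-bromobenzene
Product: 8 (4-(benzyloxy)-2-{[2,4-bis(benzyloxy)phenyl]methoxy}-5-bromophenyl)[3,5-bis(benzyloxy)phenyl]methanol (racemic carbinol), via arylmagnesium bromide 7 (not isolated)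
Conditions: 6, Mg, THF, reflux; then 5, THF, 0 °C; H2O
Reagents that add atoms: none
Why: Grignard 1,2-addition to the aldehyde is much faster than halogen–magnesium exchange at the aryl bromide, and the new carbinol centre is erased in step 5, so its configuration does not matter.

Step 5
Reactants: 8 the diaryl carbinol
Product: 9 (4-(benzyloxy)-2-{[2,4-bis(benzyloxy)phenyl]methoxy}-5-bromophenyl)[3,5-bis(benzyloxy)phenyl]methanone
Conditions: MnO2, CH2Cl2, rt
Reagents that add atoms: none
Why: MnO2 oxidation of a doubly benzylic alcohol to the benzophenone leaves the ethers and the aryl bromide untouched.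

Step 6
Reactants: 9 the benzophenone
Product: 10 hydrazone of 9 (E/Z mixture)
Conditions: N2H4·H2O (excess), AcOH (cat.), EtOH, 100 °C, sealed tube
Reagents that add atoms: hydrazine NN
Why: Hydrazone condensation under the forcing conditions usual for ortho-alkoxybenzophenones, with no other electrophilic group in the molecule.

Step 7
Reactants: 10 the hydrazone
Product: 12 (2S,3R)-6-(benzyloxy)-2-[2,4-bis(benzyloxy)phenyl]-3-[3,5-bis(benzyloxy)phenyl]-5-bromo-2,3-dihydro-1-benzofuran (cis), via diaryldiazomethane 11 (not isolated)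
Conditions: MnO2, CH2Cl2, rt; filter; Rh2(R-PTAD)4 (1 mol %), CH2Cl2, 0 °C
Reagents that add atoms: none
Why: Dehydrogenation gives the diaryldiazomethane, whose donor/donor rhodium carbene undergoes enantioselective intramolecular 1,5-C–H insertion into the ether CH2 activated by oxygen and the electron-rich aryl group; the chiral carboxylate ligands set C3 as R and the concerted insertion gives the cis-2,3 isomer.

Step 8
Reactants: 12 the cis-dihydrobenzofuran
Product: 13 (2R,3R)-6-(benzyloxy)-2-[2,4-bis(benzyloxy)phenyl]-3-[3,5-bis(benzyloxy)phenyl]-5-bromo-2,3-dihydro-1-benzofuran (trans)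
Conditions: TFA (cat.), CH2Cl2, 0 °C to rt
Reagents that add atoms: none
Why: Acid-catalysed epimerisation, in which reversible heterolysis of the O1–C2 bond is assisted by the 2,4-bis(benzyloxy)phenyl group and re-closure under thermodynamic control places the C2 aryl group trans to the untouched C3 aryl group.

Step 9
Reactants: 13 the trans bromide
Product: 15 (2R,3R)-6-(benzyloxy)-2-[2,4-bis(benzyloxy)phenyl]-3-[3,5-bis(benzyloxy)phenyl]-2,3-dihydro-1-benzofuran-5-carbaldehyde, via aryllithium 14 (not isolated)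
Conditions: n-BuLi, THF, −78 °C; DMF; H2O
Reagents that add atoms: N,N-dimethylformamide CN(C)C=O
Why: Bromine–lithium exchange and formylation with DMF (Bouveault aldehyde synthesis) outrun benzylic deprotonation at −78 °C, so both stereocentres persist.

Step 10
Reactants: 16 3,5-dihydroxybenzaldehyde
Product: 17 3,5-bis(methoxymethoxy)benzaldehyde
Conditions: MOMCl, i-Pr2NEt, CH2Cl2, 0 °C to rt
Reagents that add atoms: chloromethyl methyl ether COCCl
Why: O-alkylation of both phenols to MOM acetals, which later direct the metalation and leave together with the auxiliary.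

Step 11
Reactants: 2 [2,4-bis(benzyloxy)phenyl]methanol
Product: 18 diethyl {[2,4-bis(benzyloxy)phenyl]methyl}phosphonate
Conditions: ZnI2, P(OEt)3, toluene, reflux
Reagents that add atoms: triethyl phosphite CCOP(OCC)OCC
Why: ZnI2-mediated Michaelis–Arbuzov-type reaction converts the electron-rich benzylic alcohol directly into the phosphonate, so no labile benzylic halide has to be isolated.

Step 12
Reactants: 18 the phosphonate; 17 3,5-bis(methoxymethoxy)benzaldehyde
Product: 19 (E)-2,4-bis(benzyloxy)-3',5'-bis(methoxymethoxy)stilbene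
Conditions: KOt-Bu, THF, 0 °C to rt
Reagents that add atoms: none
Why: Horner–Wadsworth–Emmons olefination of an aryl aldehyde with a benzylic phosphonate should give the E-stilbene.

Step 13
Reactants: 20 3,5-bis(benzyloxy)benzaldehyde; 21 (S)-2-methylpropane-2-sulfinamide
Product: 22 (S,E)-N-[3,5-bis(benzyloxy)benzylidene]-2-methylpropane-2-sulfinamide
Conditions: Ti(OEt)4, THF, rt
Reagents that add atoms: none
Why: Ti(OEt)4-mediated condensation gives the E-configured N-sulfinyl aldimine without touching the sulfur stereocentre.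

Step 14
Reactants: 19 the stilbene; 22 the sulfinyl aldimine
Product: 24 (S)-N-{(R)-[3,5-bis(benzyloxy)phenyl][4-{(E)-2-[2,4-bis(benzyloxy)phenyl]ethenyl}-2,6-bis(methoxymethoxy)phenyl]methyl}-2-methylpropane-2-sulfinamide, via aryllithium 23 (not isolated)
Conditions: 19, n-BuLi, TMEDA, THF, −20 °C; then 22, −78 °C; H2O
Reagents that add atoms: none
Why: Directed ortho-metalation at the position flanked by both OMOM groups, then 1,2-addition of the aryllithium to the N-sulfinyl aldimine through the open transition state usual in THF, sets the diarylmethyl centre as R under control of the sulfur stereocentre, and the minor epimer can be removed by chromatography.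

Step 15
Reactants: 24 the sulfinamide
Product: 25 2-{(R)-amino[3,5-bis(benzyloxy)phenyl]methyl}-5-{(E)-2-[2,4-bis(benzyloxy)phenyl]ethenyl}benzene-1,3-diol
Conditions: HCl (dioxane)/MeOH, rt to 40 °C; aq. NaHCO3
Reagents that add atoms: none
Why: Acidic methanolysis cleaves the N-sulfinyl group and both MOM acetals in one operation while the benzyl ethers stay, and the ammonium form resists ionisation of the benzhydrylic C–N bond, in line with the acid hydrolysis used to prepare Betti bases.

Step 16
Reactants: 25 the aminoresorcinol; 15 the aldehyde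
Product: 27 (2S,4R)-2-{(2R,3R)-6-(benzyloxy)-2-[2,4-bis(benzyloxy)phenyl]-3-[3,5-bis(benzyloxy)phenyl]-2,3-dihydro-1-benzofuran-5-yl}-4-[3,5-bis(benzyloxy)phenyl]-7-{(E)-2-[2,4-bis(benzyloxy)phenyl]ethenyl}-3,4-dihydro-2H-1,3-benzoxazin-5-ol, via o-hydroxyaryl imine 26 (not isolated)
Conditions: 4 Å molecular sieves, CH2Cl2/EtOH, rt; filtered, concentrated, used without chromatography
Reagents that add atoms: none
Why: Condensation of a Betti-type o-hydroxybenzylamine with an aryl aldehyde and ring–chain tautomerisation (6-endo-trig addition of a phenol O–H to the C=N bond of 26) is the standard entry to 2,4-diaryl-1,3-benzoxazines; the two phenol groups of 25 are equivalent so only one constitution can form, and the trans-2,4 ring form should prevail because the 4-aryl group stands pseudoaxial to avoid the 5-OH while the 2-aryl group stays equatorial.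

Step 17
Reactants: 27 the 1,3-benzoxazine
Product: 31 (2R,3R)-2-{(2R,3R)-6-(benzyloxy)-2-[2,4-bis(benzyloxy)phenyl]-3-[3,5-bis(benzyloxy)phenyl]-2,3-dihydro-1-benzofuran-5-yl}-3-[3,5-bis(benzyloxy)phenyl]-6-{(E)-2-[2,4-bis(benzyloxy)phenyl]ethenyl}-2,3-dihydro-1-benzofuran-4-ol, via N-amino adduct 28 (not isolated), via isodiazene 29 (not isolated), via singlet 1,5-diradical 30 (not isolated)
Conditions: N-(benzyloxy)-N-(pivaloyloxy)-4-(trifluoromethyl)benzamide (1.5 equiv), THF, 45 °C, argon
Reagents that add atoms: none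
Why: Proposed new method: the N–H of ring tautomer 27 displaces pivalate at the nitrogen of the anomeric amide to give 28, which expels benzyl 4-(trifluoromethyl)benzoate to leave isodiazene 29, and loss of N2 gives the caged singlet 1,5-diradical 30 whose termini C2 and C3 combine, so the six-membered oxazine ring contracts to the five-membered dihydrofuran ring and the two large fragments become joined by a C–C bond. The closest known reaction type is the nitrogen deletion of secondary bis-benzylic amines through 1,1-diazenes, which includes six-to-five contractions of benzo-fused and 2,6-diaryl-substituted azacycles with retention at both carbons; what is new is that the nitrogen belongs to an N,O-acetal. The only ring closed is the dihydrofuran ring, by intramolecular radical–radical combination between C2 and C3 (1,5-closure across the O1–C7a–C3a tether). C3 keeps the R configuration set in step 14 because the radical centres are born within bonding distance and should collapse faster than the C3–C3a bond can rotate, a rotation that the two ortho oxygen substituents (O1 and 4-OH) slow further; C2 is set trans to it by least-motion collapse of the trans ring tautomer and by the steric bias of the planar α-aryloxybenzyl radical to bond with its aryl group anti to the C3 aryl group. The step needs chemoselectivity for the oxazine nitrogen and clean recombination: imine 26 has no N–H and drains through the ring–chain equilibrium that the released pivalic acid catalyses, the free phenol is too weak a nucleophile under neutral conditions, neither radical carries a β-hydrogen so disproportionation is excluded, and both C–N bonds are weak enough for N2 loss at a temperature that spares the stilbene and the first dihydrobenzofuran.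

Step 18
Reactants: 31 nonabenzyl ether of the target
Product: 32 target
Conditions: BCl3 (CH2Cl2 solution, excess), pentamethylbenzene (excess), CH2Cl2, −78 °C; MeOH
Reagents that add atoms: none
Why: Lewis-acid debenzylation with BCl3 and pentamethylbenzene as a non-basic cation scavenger should remove all nine aryl benzyl ethers at low temperature without touching the stilbene double bond that rules out hydrogenolysis, and any reversible opening at C2 of either dihydrofuran ring returns to the trans isomer because C3 stays fixed.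

Compound list
1 | 2,4-bis(benzyloxy)benzaldehyde | O=Cc1ccc(OCc2ccccc2)cc1OCc1ccccc1 | starting material
2 | [2,4-bis(benzyloxy)phenyl]methanol | OCc1ccc(OCc2ccccc2)cc1OCc1ccccc1 | intermediate
3 | 5-bromo-2,4-dihydroxybenzaldehyde | O=Cc1cc(Br)c(O)cc1O | starting material
4 | 4-(benzyloxy)-5-bromo-2-hydroxybenzaldehyde | O=Cc1cc(Br)c(OCc2ccccc2)cc1O | intermediate
5 | 4-(benzyloxy)-2-{[2,4-bis(benzyloxy)phenyl]methoxy}-5-bromobenzaldehyde | O=Cc1cc(Br)c(OCc2ccccc2)cc1OCc1ccc(OCc2ccccc2)cc1OCc1ccccc1 | intermediate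
6 | 1,3-bis(benzyloxy)-5-bromobenzene | Brc1cc(OCc2ccccc2)cc(OCc2ccccc2)c1 | starting material
7 | [3,5-bis(benzyloxy)phenyl]magnesium bromide | Br[Mg]c1cc(OCc2ccccc2)cc(OCc2ccccc2)c1 | intermediate
8 | (4-(benzyloxy)-2-{[2,4-bis(benzyloxy)phenyl]methoxy}-5-bromophenyl)[3,5-bis(benzyloxy)phenyl]methanol, racemic | OC(c1cc(OCc2ccccc2)cc(OCc2ccccc2)c1)c1cc(Br)c(OCc2ccccc2)cc1OCc1ccc(OCc2ccccc2)cc1OCc1ccccc1 | intermediate
9 | (4-(benzyloxy)-2-{[2,4-bis(benzyloxy)phenyl]methoxy}-5-bromophenyl)[3,5-bis(benzyloxy)phenyl]methanone | O=C(c1cc(OCc2ccccc2)cc(OCc2ccccc2)c1)c1cc(Br)c(OCc2ccccc2)cc1OCc1ccc(OCc2ccccc2)cc1OCc1ccccc1 | intermediate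
10 | hydrazone of 9 (E/Z mixture) | NN=C(c1cc(OCc2ccccc2)cc(OCc2ccccc2)c1)c1cc(Br)c(OCc2ccccc2)cc1OCc1ccc(OCc2ccccc2)cc1OCc1ccccc1 | intermediate
11 | diaryldiazomethane derived from 10 | [N-]=[N+]=C(c1cc(OCc2ccccc2)cc(OCc2ccccc2)c1)c1cc(Br)c(OCc2ccccc2)cc1OCc1ccc(OCc2ccccc2)cc1OCc1ccccc1 | intermediate
12 | (2S,3R)-6-(benzyloxy)-2-[2,4-bis(benzyloxy)phenyl]-3-[3,5-bis(benzyloxy)phenyl]-5-bromo-2,3-dihydro-1-benzofuran (cis) | c1ccccc1COc1cc(OCc7ccccc7)cc([C@@H]2c3cc(Br)c(OCc7ccccc7)cc3O[C@@H]2c2ccc(OCc7ccccc7)cc2OCc2ccccc2)c1 | intermediate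
13 | (2R,3R)-6-(benzyloxy)-2-[2,4-bis(benzyloxy)phenyl]-3-[3,5-bis(benzyloxy)phenyl]-5-bromo-2,3-dihydro-1-benzofuran (trans) | c1ccccc1COc1cc(OCc7ccccc7)cc([C@@H]2c3cc(Br)c(OCc7ccccc7)cc3O[C@H]2c2ccc(OCc7ccccc7)cc2OCc2ccccc2)c1 | intermediate
14 | (2R,3R)-5-lithio analogue of 13 | c1ccccc1COc1cc(OCc7ccccc7)cc([C@@H]2c3cc([Li])c(OCc7ccccc7)cc3O[C@H]2c2ccc(OCc7ccccc7)cc2OCc2ccccc2)c1 | intermediate
15 | (2R,3R)-6-(benzyloxy)-2-[2,4-bis(benzyloxy)phenyl]-3-[3,5-bis(benzyloxy)phenyl]-2,3-dihydro-1-benzofuran-5-carbaldehyde | c1ccccc1COc1cc(OCc7ccccc7)cc([C@@H]2c3cc(C=O)c(OCc7ccccc7)cc3O[C@H]2c2ccc(OCc7ccccc7)cc2OCc2ccccc2)c1 | intermediate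
16 | 3,5-dihydroxybenzaldehyde | O=Cc1cc(O)cc(O)c1 | starting material
17 | 3,5-bis(methoxymethoxy)benzaldehyde | O=Cc1cc(OCOC)cc(OCOC)c1 | intermediate
18 | diethyl {[2,4-bis(benzyloxy)phenyl]methyl}phosphonate | CCOP(=O)(Cc1ccc(OCc2ccccc2)cc1OCc1ccccc1)OCC | intermediate
19 | (E)-2,4-bis(benzyloxy)-3',5'-bis(methoxymethoxy)stilbene | COCOc1cc(/C=C/c2ccc(OCc3ccccc3)cc2OCc2ccccc2)cc(OCOC)c1 | intermediate
20 | 3,5-bis(benzyloxy)benzaldehyde | O=Cc1cc(OCc2ccccc2)cc(OCc2ccccc2)c1 | starting material
21 | (S)-2-methylpropane-2-sulfinamide | CC(C)(C)[S@](=O)N | starting material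
22 | (S,E)-N-[3,5-bis(benzyloxy)benzylidene]-2-methylpropane-2-sulfinamide | CC(C)(C)[S@](=O)/N=C/c1cc(OCc2ccccc2)cc(OCc2ccccc2)c1 | intermediate
23 | 4'-lithio derivative of 19 (lithium between the two OMOM groups) | COCOc1cc(/C=C/c2ccc(OCc3ccccc3)cc2OCc2ccccc2)cc(OCOC)c1[Li] | intermediate
24 | (S)-N-{(R)-[3,5-bis(benzyloxy)phenyl][4-{(E)-2-[2,4-bis(benzyloxy)phenyl]ethenyl}-2,6-bis(methoxymethoxy)phenyl]methyl}-2-methylpropane-2-sulfinamide | CC(C)(C)[S@](=O)N[C@H](c1cc(OCc2ccccc2)cc(OCc2ccccc2)c1)c1c(OCOC)cc(/C=C/c2ccc(OCc3ccccc3)cc2OCc2ccccc2)cc1OCOC | intermediate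
25 | 2-{(R)-amino[3,5-bis(benzyloxy)phenyl]methyl}-5-{(E)-2-[2,4-bis(benzyloxy)phenyl]ethenyl}benzene-1,3-diol | N[C@H](c1cc(OCc2ccccc2)cc(OCc2ccccc2)c1)c1c(O)cc(/C=C/c2ccc(OCc3ccccc3)cc2OCc2ccccc2)cc1O | intermediate
26 | (E)-aldimine of 15 with 25, R at the benzhydryl carbon, open-chain tautomer of 27 | c1ccccc1COc1cc(OCc7ccccc7)cc([C@@H]2c3cc(/C=N/[C@H](c4cc(OCc7ccccc7)cc(OCc7ccccc7)c4)c4c(O)cc(/C=C/c6ccc(OCc7ccccc7)cc6OCc6ccccc6)cc4O)c(OCc7ccccc7)cc3O[C@H]2c2ccc(OCc7ccccc7)cc2OCc2ccccc2)c1 | intermediate
27 | (2S,4R)-2,4-trans-3,4-dihydro-2H-1,3-benzoxazin-5-ol carrying the dihydrobenzofuran-5-yl group of 15 at C2, 3,5-bis(benzyloxy)phenyl at C4 and the (E)-2,4-bis(benzyloxy)styryl group at C7 | c1ccccc1COc1cc(OCc7ccccc7)cc([C@@H]2c3cc([C@@H]4Oc5cc(/C=C/c6ccc(OCc7ccccc7)cc6OCc6ccccc6)cc(O)c5[C@H](N4)c4cc(OCc7ccccc7)cc(OCc7ccccc7)c4)c(OCc7ccccc7)cc3O[C@H]2c2ccc(OCc7ccccc7)cc2OCc2ccccc2)c1 | intermediate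
28 | N3-[benzyloxy(4-trifluoromethylbenzoyl)amino] derivative of 27 | c1ccccc1COc1cc(OCc7ccccc7)cc([C@@H]2c3cc([C@@H]4Oc5cc(/C=C/c6ccc(OCc7ccccc7)cc6OCc6ccccc6)cc(O)c5[C@H](N4N(OCc7ccccc7)C(=O)c7ccc(cc7)C(F)(F)F)c4cc(OCc7ccccc7)cc(OCc7ccccc7)c4)c(OCc7ccccc7)cc3O[C@H]2c2ccc(OCc7ccccc7)cc2OCc2ccccc2)c1 | intermediate
29 | isodiazene (1,1-diazene) of 27 | c1ccccc1COc1cc(OCc7ccccc7)cc([C@@H]2c3cc([C@@H]4Oc5cc(/C=C/c6ccc(OCc7ccccc7)cc6OCc6ccccc6)cc(O)c5[C@H]([N+]4=[N-])c4cc(OCc7ccccc7)cc(OCc7ccccc7)c4)c(OCc7ccccc7)cc3O[C@H]2c2ccc(OCc7ccccc7)cc2OCc2ccccc2)c1 | intermediate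
30 | singlet 1,5-diradical (α-aryloxybenzyl radical at C2, diarylmethyl radical at C3) | c1ccccc1COc1cc(OCc7ccccc7)cc([C@@H]2c3cc([CH]Oc5cc(/C=C/c6ccc(OCc7ccccc7)cc6OCc6ccccc6)cc(O)c5[CH]c4cc(OCc7ccccc7)cc(OCc7ccccc7)c4)c(OCc7ccccc7)cc3O[C@H]2c2ccc(OCc7ccccc7)cc2OCc2ccccc2)c1 | intermediate
31 | nonabenzyl ether of the target, all four ring stereocentres R, both dihydrofuran rings trans, free 4-OH | c1ccccc1COc1cc(OCc7ccccc7)cc([C@@H]2c3cc([C@@H]4Oc5cc(/C=C/c6ccc(OCc7ccccc7)cc6OCc6ccccc6)cc(O)c5[C@H]4c4cc(OCc7ccccc7)cc(OCc7ccccc7)c4)c(OCc7ccccc7)cc3O[C@H]2c2ccc(OCc7ccccc7)cc2OCc2ccccc2)c1 | intermediate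
32 | target | Oc1cc(O)cc([C@@H]2c3cc([C@@H]4Oc5cc(/C=C/c6ccc(O)cc6O)cc(O)c5[C@H]4c4cc(O)cc(O)c4)c(O)cc3O[C@H]2c2ccc(O)cc2O)c1 | target

Total step count: 18. Longest linear sequence: 11 steps (1 or 2, then 3 to 9 and 16 to 18).

Steps most likely to fail

1. Step 17.
- What may go wrong: amination of the hindered, weakly nucleophilic N,O-acetal nitrogen may be slow while the ring–chain equilibrium lies on the imine side. Rotation about the C3–C3a bond in the diradical may also erode the configuration at C3 before the bond forms.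
- What is not critical: erosion at C2 alone, because brief acid treatment as in step 8 would equilibrate C2 to trans.
- Fallback (known o-quinone methide/sulfur ylide [4+1] annulation): it sets out from aldehyde 15 and amine 25 and comes back at 31. NaBH4 reduction of 15 should give the benzylic alcohol F1. With tetrahydrothiophene and HBF4·OEt2 in CH2Cl2 this is converted into the sulfonium tetrafluoroborate F2. When 25 is warmed with F2 and Cs2CO3 in MeCN, F2 is deprotonated to the sulfonium ylide F3 while 25 loses ammonia to give the o-quinone methide F4. Conjugate addition of F3 to F4, then displacement of tetrahydrothiophene by the phenoxide, closes the trans-dihydrofuran ring directly. The configuration at C3 is then no longer relayed from step 14, so 31 is expected together with its (2S,3S) diastereomer F5. The two can be separated by chromatography because the first dihydrobenzofuran is enantiopure.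

2. Step 14.
- What may go wrong: the di-ortho-substituted aryllithium may add to the aldimine so slowly that proton transfer and decay of the aryllithium compete. Internal chelation by the OMOM groups may also blur the open transition state and lower the facial selectivity.
- Fallback (polarity reversal): it sets out from aryllithium 23 and comes back at 24. Quenching 23 with DMF should give the aldehyde F6. Condensation with 21 (Ti(OEt)4, THF) gives the sulfinyl aldimine F7. Grignard reagent 7 is then added in CH2Cl2/toluene at −48 °C, where the chelated chair transition state should deliver the same sulfinamide 24 (S at sulfur, R at carbon).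

3. Step 18.
- What may go wrong: cleavage of nine ethers may be incomplete, and the liberated, very electron-rich decaphenol may decompose by air oxidation or acid during work-up and chromatography.
- Fallback (protecting-group exchange instead of direct release): it sets out from 31 and comes back at 32. After the BCl3/pentamethylbenzene treatment and MeOH quench, the crude material is concentrated and acetylated at once (Ac2O, pyridine, DMAP) to the decaacetate F8, which tolerates chromatography and can be purified rigorously. Transesterification with K2CO3 in degassed MeOH at 0 °C, followed by neutralisation, then releases 32 under conditions free of Lewis acid.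

Further compounds
F1 | step 17 | {(2R,3R)-6-(benzyloxy)-2-[2,4-bis(benzyloxy)phenyl]-3-[3,5-bis(benzyloxy)phenyl]-2,3-dihydro-1-benzofuran-5-yl}methanol | c1ccccc1COc1cc(OCc7ccccc7)cc([C@@H]2c3cc(CO)c(OCc7ccccc7)cc3O[C@H]2c2ccc(OCc7ccccc7)cc2OCc2ccccc2)c1
F2 | step 17 | S-benzylic tetrahydrothiophenium tetrafluoroborate derived from F1 | c1ccccc1COc1cc(OCc7ccccc7)cc([C@@H]2c3cc(C[S+]8CCCC8)c(OCc7ccccc7)cc3O[C@H]2c2ccc(OCc7ccccc7)cc2OCc2ccccc2)c1.F[B-](F)(F)F
F3 | step 17 | sulfonium ylide derived from F2 | c1ccccc1COc1cc(OCc7ccccc7)cc([C@@H]2c3cc([CH-][S+]8CCCC8)c(OCc7ccccc7)cc3O[C@H]2c2ccc(OCc7ccccc7)cc2OCc2ccccc2)c1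
F4 | step 17 | o-quinone methide derived from 25 by loss of ammonia | O=C1C=C(/C=C/c2ccc(OCc3ccccc3)cc2OCc2ccccc2)C=C(O)C1=Cc1cc(OCc2ccccc2)cc(OCc2ccccc2)c1
F5 | step 17 | diastereomer of 31 with (2S,3S) configuration in the styryl-bearing dihydrobenzofuran | c1ccccc1COc1cc(OCc7ccccc7)cc([C@@H]2c3cc([C@H]4Oc5cc(/C=C/c6ccc(OCc7ccccc7)cc6OCc6ccccc6)cc(O)c5[C@@H]4c4cc(OCc7ccccc7)cc(OCc7ccccc7)c4)c(OCc7ccccc7)cc3O[C@H]2c2ccc(OCc7ccccc7)cc2OCc2ccccc2)c1
F6 | step 14 | 4-{(E)-2-[2,4-bis(benzyloxy)phenyl]ethenyl}-2,6-bis(methoxymethoxy)benzaldehyde | COCOc1cc(/C=C/c2ccc(OCc3ccccc3)cc2OCc2ccccc2)cc(OCOC)c1C=O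
F7 | step 14 | (S,E)-N-sulfinyl aldimine of F6 | CC(C)(C)[S@](=O)/N=C/c1c(OCOC)cc(/C=C/c2ccc(OCc3ccccc3)cc2OCc2ccccc2)cc1OCOC
F8 | step 18 | decaacetate of the target | CC(=O)Oc1cc(OC(C)=O)cc([C@@H]2c3cc([C@@H]4Oc5cc(/C=C/c6ccc(OC(C)=O)cc6OC(C)=O)cc(OC(C)=O)c5[C@H]4c4cc(OC(C)=O)cc(OC(C)=O)c4)c(OC(C)=O)cc3O[C@H]2c2ccc(OC(C)=O)cc2OC(C)=O)c1
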